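Amounts first: at 8.1 min the epsilon run held 0.0576 M of J, so 0.0424 M of Q and 0.0524 M of X were left. Q is the limiting reagent of the epsilon run, charged at 0.100 M against 0.110 M of X. The zeta run has the epsilon charge, so the epsilon readings served for its first 8.1 min, and I had to reckon the tail.

all flasks: Z 0.00100 M
- epsilon: Q 0.100 M; X 0.110 M
- theta: Q 0.0500 M; X 0.0600 M
- gamma: Q 0.150 M; X 0.110 M
- zeta: Q 0.100 M; X 0.110 M; time 16 min

| run | time / min | [J] / M |
|---|---|---|
| epsilon run | 1.4 | 0.0205 |
| epsilon run | 2.7 | 0.0329 |
| epsilon run | 4.0 | 0.0423 |
| epsilon run | 5.4 | 0.0485 |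
| epsilon run | 6.8 | 0.0532 |
| epsilon run | 8.1 | 0.0576 |
| theta run | 1.4 | 0.0091 |
| theta run | 2.7 | 0.0134 |
| theta run | 4.0 | 0.0203 |
| theta run | 5.4 | 0.0232 |
| theta run | 6.8 | 0.0258 |
| theta run | 8.1 | 0.0298 |
| gamma run | 1.4 | 0.0222 |
| gamma run | 2.7 | 0.0339 |
| gamma run | 4.0 | 0.0467 |
| gamma run | 5.4 | 0.0559 |
| gamma run | 6.8 | 0.0608 |
| gamma run | 8.1 | 0.0667 |

(readings scatter by 0.001 M)

1. order of the initial rate in [X], near the charge of the epsilon run, the rate being that where two percent of its Q are J
2. order of the initial rate in [Q], near the charge of the epsilon run, the rate being that where two percent of its Q are J (one fixed amount of J, the same in the runs compared)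
3. the theta run starts with 0.0500 M less of Q and of X than the epsilon run, and with no J. Compared where both hold the same amount of Q, once fifteen percent of what the theta run was charged with has turned into J, is the theta run faster, slower or alike (within a tenth)?
4. J in the zeta run at 16 min, as a share of the Q charged

- Overall: Q + X -> J, with Z as catalyst.
- Constant volume, constant temperature.
- Readings of a species count what is bound in complexes too.
- "The second partner" is X.
- An order is taken over about fifteen percent of the charge, up and down.

My first way used the late constant κ, the mean rate over a late stretch divided by [Q][X] at the stretch's midpoint in J. It is an effective second-order constant. From 4.0 min to 8.1 min the epsilon run made J at 0.00373 M min⁻¹, with 0.0499 M of J at the midpoint, which gave κ = 1.24 M⁻¹ min⁻¹. I then sought the gain after 8.1 min that agrees with κ at its own midpoint. It came to 0.0153 M, so J reached 72.9 % of the Q charged.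

My second way ignored Q and X. The last two epsilon gains over equal stretches were 0.0156 M and 0.00910 M, a ratio of 0.583. Repeating that ratio for 3 more stretches reached 16.2 min, close to 16 min, and gave 67.8 %, less than the first way.

The ratio way cheated. Its series sums to a ceiling of 0.0703 M of J, where the rate would reach zero with 0.0297 M of Q and 0.0397 M of X still present. Yet κ, read over the same two stretches, went from 1.41 M⁻¹ min⁻¹ to 1.26 M⁻¹ min⁻¹, a reading that carries the scatter and shows no approach to zero. That same fall warned me that my figure ran high. The midpoint shortcut was the smaller error: the mean of the end products lay 3.76 % above the midpoint product, against a fall of 10.3 % in κ. I committed to 72.9 % as an upper-side figure.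

The forecast gave orders of 0.95 in X (0.65 to 1.25) and 0.25 in Q (0.05 to 0.5), called the theta run faster, and put the zeta run at 73 % (68 % to 79 %). From its comparison of the theta and epsilon runs at equal Q it concluded that “accumulated J inhibits, or the catalyst has aged”.

The zeta run gave 70.8 %. Near the epsilon charge the orders came to 1.0 in X and 0.25 in Q, and where the theta and epsilon runs held the same amount of Q, the theta run was faster than the epsilon run, by a ratio of 2.4. From the epsilon reading at 8.1 min, that share means a tail κ of 1.02 M⁻¹ min⁻¹, less than my 1.24 M⁻¹ min⁻¹. In the gamma run, its own late κ of 0.981 M⁻¹ min⁻¹ puts J at half its Q by 10.8 min, sooner than the simulated 11.4 min.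

    Z + Q ⇌ ZQ, settled at all times (37.20 M⁻¹)
    ZQ + X → J + Z + L (439.8 M⁻¹ min⁻¹)
    Z + L ⇌ ZL, settled at all times (93.50 M⁻¹)
    Z + Gy → Oz

In the zeta run, Gy took 4.36 × 10⁻⁴ M of the Z into Oz at once, leaving 5.64 × 10⁻⁴ M. ZQ + X → J + Z + L then ran through to 16 min, with L binding Z as ZL along the way, and at that time free Z held 11.5 % of that Z, ZQ held 12.5 %, and ZL, by then the resting state, held 76.0 %.

The runs were computed from invented constants; noise was put on by code.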